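- The number we want is the leftover of J, since Saturday's Q at 6.00 h reads 0.8 %, less than Friday's 3.4 %, and Saturday had the larger charge of J.

| setting | Friday's | Monday's | Saturday's | maple | ash | birch | oak |
|---|---|---|---|---|---|---|---|
| E | 1 M | 1 M | 1 M | 1.0 M | 1.0 M | 1.0 M | 1.0 M |
| J | 0.37 equiv | 0.55 equiv | 0.99 equiv | 0.300 equiv | 0.400 equiv | 0.600 equiv | 1.00 equiv |
| remark | run made earlier | run made earlier | run made earlier |  |  |  |  |
| time |  |  |  | 12 h | 12 h | 12 h | 12 h |

| run | time / h | Q / % | D / % | E / % |
|---|---|---|---|---|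
| Friday's | 0.500 | 2.7 | 2.7 | 93.9 |
| Friday's | 1.50 | 3.9 | 9.1 | 81.2 |
| Friday's | 3.00 | 3.8 | 11.9 | 64.1 |
| Friday's | 4.00 | 4.1 | 12.5 | 55.8 |
| Friday's | 6.00 | 3.4 | 11.1 | 43.8 |
| Monday's | 1.33 | 2.6 | 8.8 | 82.5 |
| Monday's | 2.50 | 3.0 | 12.9 | 68.1 |
| Monday's | 4.00 | 2.3 | 14.8 | 52.6 |
| Monday's | 5.00 | 1.7 | 14.9 | 43.7 |
| Monday's | 6.00 | 1.8 | 15.0 | 37.6 |
| Saturday's | 0.500 | 1.6 | 3.9 | 93.1 |
| Saturday's | 1.50 | 1.4 | 10.8 | 80.0 |
| Saturday's | 3.00 | 1.0 | 15.0 | 60.6 |
| Saturday's | 4.00 | 1.1 | 16.2 | 50.1 |
| Saturday's | 6.00 | 0.8 | 17.2 | 33.3 |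

(each reading ± 0.3 percentage points)

- "hardly changes" means that all values lie within two and a half points (for a concentration: within two and a half percent of the largest)

1. amount of Q at the end, in percent of the E charged for maple, ash, birch, oak, in this order
2. how that number moves from the first to the last of them (rises, then falls / falls all the way / hardly changes / falls, then rises / rises all the way)

- J is not read, so we reckon it. On Friday at 4.00 h, E gone beyond Q reads 40.1 %, more than the 37.0 % of J charged.
- One J per E lost therefore fails. We assume one J per two E lost unseen, so J used is D plus half of the unseen loss.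
- Friday's J used then goes from 22.0 % at 3.00 h to 31.9 % at 6.00 h, a flow of 0.0332 h⁻¹.
- We divide that flow by the mean J left and the mean Q, both as fractions of the charge, and get 8.78 h⁻¹. This reading is our catch constant, the rate at which Q is caught per unit of Q and per unit of J left.
- The catch half-life of Q is ln(2) over the catch constant times J left. At maple's charge it is 0.263 h, shorter than 12 h.
- First extreme: J stays ample, and Q is flow over catch rate. Saturday's flow and J left at 6.00 h give 0.981 %. We expect oak to end below that.
- Second extreme: J is gone, and Q has no catcher. Friday's J left at 6.00 h, 5.05 %, is less than the gap of 7.00 % between Friday's charge and maple's. J, the limiting reagent, should thus be near its end in maple by then, and we put maple's Q at no less than Friday's 3.4 %.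
- Ash and birch lie between, so we expect a steady fall.
- The forecast gives 2.6 %, 1.9 %, 0.9 % and 0.3 %, falls all the way, on the ground “Q therefore falls steadily with equivalents”, and its maple value lies under our floor.
- The flask gives 5.55 %, 3.01 %, 0.855 % and 0.226 %: falls all the way. Maple stands above our floor. Oak stands below our ceiling.

    E ⇌ Q + Z (K = 0.0520 M, k = 0.00200 min⁻¹)
    J + Q → D (k = 0.160 L mol⁻¹ min⁻¹)
    E + D → G (k = 0.00930 L mol⁻¹ min⁻¹)

- In maple, J + Q → D ran while J lasted: J stood at 6.85 % of its charge at 6.00 h and 0.25 % at 12.0 h, when the half-life of Q by this step was 95 h, longer than 12 h. Maple's Q stood at 5.73 % at 6.00 h and 5.55 % at 12.0 h, while D stood at 3.06 % at 12.0 h. In oak, J stood at 46.5 % of its charge at 12.0 h, our estimated catch constant puts the catch half-life at 0.170 h, shorter than 12 h, and oak's Q stood at 0.226 %.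

Readings and results were generated by integration for an exercise; the scatter is artificial.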